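(All runs are calculated with constants of no real substance; scatter was added.)

Dusk and summer follow one recipe and differ in c(initiator) and in time; the earlier runs show what such a flask does.

| flask | substrate | gas | initiator | remark | time |
|---|---|---|---|---|---|
| west | 0.050 M | 1.8 mM (held) | 0.56 mM | run made earlier |  |
| north | 0.050 M | 1.8 mM (held) | 0.91 mM | run made earlier |  |
| south-west | 0.050 M | 1.8 mM (held) | 1.3 mM | run made earlier |  |
| dusk | 0.050 M | 1.8 mM (held) | 1.5 mM |  | 2.5 h |
| summer | 0.050 M | 1.8 mM (held) | 0.50 mM |  | 8.0 h |

| west: time / h | west: target / % | north: time / h | north: target / % | south-west: time / h | south-west: target / % |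
|---|---|---|---|---|---|
| 2.00 | 35.1 | 1.00 | 23.5 | 2.00 | 53.5 |
| 4.00 | 52.8 | 3.00 | 55.1 | 4.00 | 56.6 |
| 6.00 | 52.9 | 5.00 | 56.1 | 6.00 | 59.2 |
| 8.00 | 53.5 | 8.00 | 57.4 | 8.00 | 59.4 |

(readings scatter by 1 percentage point)

1. the flask that ends with the higher amount of target, in percent of the substrate charged, or "neither" when 2 percentage points or less lies between them (dusk / summer / neither)
2. final target, as a percentage of the substrate charged, in dusk
3. final target, as a percentage of the substrate charged, in summer

- at the start none of the gas is in solution

In west and north, target climbs steeply and then breaks at a knee onto a plateau, so the curve can be replaced by its mean rate up to the knee. The first readings of these runs give a rate ratio of 1.34, near the root of their initiator ratio, 1.27. The mean rate is therefore taken to grow with the root of c(initiator). The charge time, in which the mean rate makes target equal to the whole substrate charge, is 5.56 h at the west charge. South-west, not used for it, gets 54.8 % at 2.00 h against a reading of 53.5 %.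

The first way to the answer is time over charge time. Dusk has a charge time of 3.40 h and gets 73.5 %. Summer has 5.88 h and gets 136 %, more than the substrate charged, so this way cheats by running past the knee.

The second way reads the plateaus, averaged over the readings past the knee: 53.1 % in west and 58.4 % in south-west. A straight line through them against the root of c(initiator) gives north 55.9 %, where its readings average 56.2 %. The same line gives dusk 59.6 % and summer 52.5 %. The charge times put the knees at 2.02 h in dusk, earlier than its 2.5 h, and at 3.09 h in summer, earlier than its 8.0 h. The plateaus therefore stand as the reckoning, with dusk higher by 7 percentage points.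

The forecast chose dusk, with 57 % (54.5 % to 60.5 %) for dusk and 52.8 % (50.8 % to 54.5 %) for summer, on the reading “Each run then breaks sharply at a knee”.

The flasks give 60.1 % in dusk and 52.0 % in summer, so dusk ends higher.

    substrate + target → side product (k = 0.330 L mol⁻¹ min⁻¹)
    initiator → 2 initiating radical (k = 3.10 × 10⁻⁴ min⁻¹)
    gas ⇌ reagent, rate k3*(csat - [reagent]) (kL = 0.530 min⁻¹)
    substrate + initiating radical → capped initiator + first chain carrier (k = 1.20 × 10⁵ L mol⁻¹ s⁻¹)
    reagent + first chain carrier → target + second chain carrier (k = 1.60 × 10⁵ L mol⁻¹ s⁻¹)
    crystals ⇌ by-product, rate k6*(cs6 - [by-product]) while solid is left; crystals form when [by-product] > cs6 (solubility = 29.0 mM, k = 0.630 min⁻¹)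
    substrate + second chain carrier → by-product + first chain carrier (k = 38000 L mol⁻¹ s⁻¹)
    2 first chain carrier → ended chains (k = 9.40 × 10⁶ L mol⁻¹ s⁻¹)

Substrate, the limiting reagent, stands at 0 % in dusk at 2.50 h, beside 39.7 % of side product. At 1.25 h the charge time of dusk gives 36.8 %, and dusk holds 34.3 %. A neighbour of dusk charged with 3.8 × 10⁻⁴ M of initiator has a charge time of 6.75 h, which gives 37.0 % at 2.5 h; that neighbour holds 35.8 % of target, with 19.3 % of substrate left.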